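**Assumption:** the SMILES has no stereocentre and the diaryl ether axis rotates freely. The target is therefore achiral, and no step has to set or preserve configuration.

## Retrosynthetic overview
1. The one strategic bond is the diaryl ether C–O bond between C6 of ring A (the dibromophenol ring) and an oxygen of ring B (the tribromocatechol ring). It is made last.
2. Ring A acts as the carbon electrophile, an ortho-quinoid carbene released from its ortho-quinone diazide. Ring B supplies the less hindered O–H of 3,4,5-tribromocatechol (O–H insertion, no protecting groups).
3. The diazide comes from 2-amino-4,6-dibromophenol by diazotisation. The tribromocatechol comes from catechol by three brominations.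
4. No ring is formed. Both benzene rings are bought, and all five bromine atoms are in place before the coupling.

## Route

Step 1
Reactants: 1 catechol (benzene-1,2-diol)
Product: 4 3,4,5-tribromobenzene-1,2-diol, via 4-bromocatechol 2 (not isolated), via 4,5-dibromocatechol 3 (not isolated)
Conditions: Br2 (3.0 equiv, dropwise), AcOH, 10 °C to rt, 16 h; pour into H2O, filter, recrystallise (CHCl3)
Reagents that add atoms: bromine, BrBr
Why: Electrophilic aromatic bromination places the first two Br atoms para to the two OH groups (C4, then C5), the third can only enter one of the two equivalent ortho sites (C3 = C6), and each Br deactivates the ring, so with exactly 3.0 equiv the tetrabromide stays minor and is removed by recrystallisation.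

Step 2
Reactants: 5 2-amino-4,6-dibromophenol
Product: 7 2,4-dibromo-6-diazocyclohexa-2,4-dien-1-one, via diazonium chloride 6 (not isolated)
Conditions: NaNO2 (1.05 equiv), 2 M aq HCl, 0–5 °C, 30 min; NaOAc to pH 5; extract (CH2Cl2), dry (Na2SO4), concentrate below 25 °C in the dark (batches of 2 g or less, behind a shield)
Reagents that add atoms: sodium nitrite, [Na+].[O-]N=O
Why: Diazotisation of the primary arylamine gives a cation whose ortho OH is acidic enough for acetate to deprotonate it to the neutral, extractable ortho-quinone diazide, while both Br atoms sit meta to the diazonium group (no halide exchange) and make the ring too electron-poor for azo self-coupling.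

Step 3
Reactants: 7 2,4-dibromo-6-diazocyclohexa-2,4-dien-1-one; 4 3,4,5-tribromobenzene-1,2-diol
Product: 10 2,3,4-tribromo-6-(3,5-dibromo-2-hydroxyphenoxy)phenol (target), via rhodium quinoid carbene 8 (not isolated), via oxonium ylide 9 (not isolated)
Conditions: Rh2(esp)2 (1 mol %; esp = α,α,α′,α′-tetramethyl-1,3-benzenedipropanoate), 4 (2.0 equiv), 4 Å MS, dry ClCH2CH2Cl, 60 °C, dark, N2; 7 added over 4 h by syringe pump; surplus 4 recovered on silica
Reagents that add atoms: none
Why: Proposed new method: site-selective O–H insertion of a dirhodium-bound ortho-quinoid carbene into a free polybromocatechol, giving the 2,2'-dihydroxydiaryl ether directly; Rh2(esp)2 adds to the diazo carbon of 7, N2 leaves, and the strongly electrophilic carbene 8 (held on the metal, which suppresses Wolff ring contraction) is attacked at the former diazo carbon by the oxygen of 4 next to C6–H, which is the less hindered and more electron-rich one (it is the donor end of the O–H···O–H···Br hydrogen-bond chain, whereas the other OH is flanked by Br and is more acidic and less nucleophilic); ylide 9 then passes its proton to the adjacent phenolate oxygen, and the aromaticity gained in ring A makes C–O formation irreversible; the site on ring A is fixed by the diazo carbon, C–Br bonds are inert to divalent rhodium, 7 is too weak a base to be protonated by 4 (so no diazonium ion and no azo coupling), and both OH groups of 10 are flanked on both sides and do not compete; the closest known reaction type is dirhodium-carbenoid O–H insertion of α-diazocarbonyl compounds into phenols and of diazonaphthoquinones into alcohols, which has not been shown for a monocyclic ortho-quinone diazide with a phenolic O–H or for site selection within a free catechol.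

## Compound list
1 | catechol (benzene-1,2-diol) | Oc1ccccc1O | starting material
2 | 4-bromocatechol (4-bromobenzene-1,2-diol) | Oc1ccc(Br)cc1O | intermediate
3 | 4,5-dibromocatechol (4,5-dibromobenzene-1,2-diol) | Oc1cc(Br)c(Br)cc1O | intermediate
4 | 3,4,5-tribromobenzene-1,2-diol (OH on C1 and C2, Br on C3 to C5, H on C6) | Oc1cc(Br)c(Br)c(Br)c1O | intermediate
5 | 2-amino-4,6-dibromophenol | Nc1cc(Br)cc(Br)c1O | starting material
6 | 3,5-dibromo-2-hydroxybenzenediazonium chloride | N#[N+]c1cc(Br)cc(Br)c1O.[Cl-] | intermediate
7 | 2,4-dibromo-6-diazocyclohexa-2,4-dien-1-one (ortho-quinone diazide of ring A) | [N-]=[N+]=C1C=C(Br)C=C(Br)C1=O | intermediate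
8 | rhodium quinoid carbene (3,5-dibromo-6-oxocyclohexa-2,4-dien-1-ylidene on an axial site of Rh2(esp)2; the dirhodium unit is drawn as one Rh atom) | O=C1C(Br)=CC(Br)=CC1=[Rh] | intermediate
9 | oxonium ylide (ring A phenolate carrying the protonated ether oxygen of ring B) | [O-]c1c(Br)cc(Br)cc1[OH+]c1cc(Br)c(Br)c(Br)c1O | intermediate
10 | 2,3,4-tribromo-6-(3,5-dibromo-2-hydroxyphenoxy)phenol (CNP0266564.0, achiral) | Oc1c(Br)cc(Br)cc1Oc1cc(Br)c(Br)c(Br)c1O | target

## Step count and risks
Total steps: 3. Longest linear sequence: 2 (1 → 4 → 10, or 5 → 7 → 10).

**Step 3 (the new step, highest risk).**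
- Failure modes:
  - The carbene may abstract hydrogen from the catechol, giving 2,4-dibromophenol and the tribromo-ortho-quinone.
  - It may ring-contract (Wolff rearrangement).
  - It may insert into the Br-flanked OH.
  - It may be captured by traces of water.
- The fallback uses only known chemistry. It sets out from 1 and comes back to the route at 10.
- Catechol 1 (3 equiv) is O-arylated with bought 5-bromo-2-fluorobenzaldehyde F1 (K2CO3, DMF, 110 °C, N2). This is an SNAr at the C–F bond ortho to the formyl group. The C–Br bond is meta to the formyl group and stays. The product is 5-bromo-2-(2-hydroxyphenoxy)benzaldehyde F2.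
- Baeyer–Villiger oxidation with mCPBA in CH2Cl2 gives 5-bromo-2-(2-hydroxyphenoxy)phenyl formate F3. Methanolysis (catalytic K2CO3, MeOH) then gives 5-bromo-2-(2-hydroxyphenoxy)phenol F4.
- Br2 (4.0 equiv) in AcOH brominates ortho and para to each free OH. In ring A this gives the 3,5-dibromo-2-hydroxy pattern. In ring B the two new Br atoms flank the Br already para to the ether oxygen, which gives 10.

**Step 1.**
- Failure modes: di-, tri- and tetrabromocatechol may co-crystallise, and some catechol may be oxidised to quinone.
- The fallback builds the pattern on a ring where only the two required positions are open and activated. It leaves 1 aside, replaces it by bought 4-bromo-2-hydroxybenzaldehyde F5, and comes back to the route at 4.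
- Br2 (2.1 equiv) in AcOH at 50 °C brominates ortho and para to the OH, which are also the positions meta to CHO. This gives 3,4,5-tribromo-2-hydroxybenzaldehyde F6.
- Dakin oxidation (H2O2, aq NaOH, 0 °C to rt) passes through 3,4,5-tribromo-2-hydroxyphenyl formate F7, which is hydrolysed in the same flask to 4.

**Step 2.**
- Failure modes: the neutral diazo oxide 7 is sensitive to light and heat, it can be lost or become hazardous on drying, and residual water would spoil step 3.
- The fallback changes the isolated species and the way 7 is released. It sets out from 5 and comes back to the route at 7.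
- Compound 5 is diazotised with NaNO2 in aqueous HBF4 at 0 °C. The sparingly soluble salt 3,5-dibromo-2-hydroxybenzenediazonium tetrafluoroborate F8 is filtered, washed with cold Et2O and stored as the more robust ionic form.
- Just before the coupling, F8 is stirred as a suspension with powdered anhydrous K2CO3 and 4 Å MS in dry CH2Cl2. Neutral 7 dissolves as it forms. The solids are filtered off and the dry solution goes straight into the syringe pump, so 7 is never handled as a solid.

## Further compounds
F1 | step 3 | 5-bromo-2-fluorobenzaldehyde (bought) | O=Cc1cc(Br)ccc1F
F2 | step 3 | 5-bromo-2-(2-hydroxyphenoxy)benzaldehyde | O=Cc1cc(Br)ccc1Oc1ccccc1O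
F3 | step 3 | 5-bromo-2-(2-hydroxyphenoxy)phenyl formate | O=COc1cc(Br)ccc1Oc1ccccc1O
F4 | step 3 | 5-bromo-2-(2-hydroxyphenoxy)phenol | Oc1cc(Br)ccc1Oc1ccccc1O
F5 | step 1 | 4-bromo-2-hydroxybenzaldehyde (bought) | O=Cc1ccc(Br)cc1O
F6 | step 1 | 3,4,5-tribromo-2-hydroxybenzaldehyde | O=Cc1cc(Br)c(Br)c(Br)c1O
F7 | step 1 | 3,4,5-tribromo-2-hydroxyphenyl formate | O=COc1cc(Br)c(Br)c(Br)c1O
F8 | step 2 | 3,5-dibromo-2-hydroxybenzenediazonium tetrafluoroborate | N#[N+]c1cc(Br)cc(Br)c1O.F[B-](F)(F)F
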